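Remark on the chemistry (assumption): ethyl 4-methylpent-3-enoate (7) is taken as a purchasable ester; if it is not at hand, acid-catalysed esterification of the commercial parent acid with ethanol supplies it.

## Analysis of the target

Epimedonin L (32) is a flavone: a 4H-chromen-4-one in which benzo ring A is fused to pyranone ring C, with phenyl ring B on C2 (flavone locants C2 to C8a and C1' to C6' are used for every intermediate below). It has no stereocenter, so the whole problem is regiochemical. Ring B is symmetric, a C4' hydroxyl flanked by prenyl groups (prenyl = 3-methylbut-2-en-1-yl) on C3' and C5', and maps onto a para-substituted phenol. Ring A is the hard part: its six carbons all differ (ring oxygen O1 on C8a, prenyl on C8, OH on C7, H on C6, OH on C5, the C4 carbonyl on C4a), and the single prenyl group must end on C8 and not on C6, a choice that direct prenylation of a 5,7-dihydroxyflavone or of a phloroglucinol ketone does not make cleanly. The sensitive groups are the three trisubstituted prenyl alkenes, each ortho to a phenol: they rule out hydrogenolysis, electrophilic halogen and strong Lewis acids, and under Brønsted acid the neighbouring hydroxyl can add across the alkene to close a 2,2-dimethylchroman. The three phenols also differ in character (C5–OH chelated to the carbonyl, C7–OH acidic and para to it, C4'–OH hindered), which matters for protection and release. The plan rests on the sequence around ring A read from C8a: oxygen on C8a, alkyl on the ortho carbon C8, oxygen on the meta carbon C7, hydrogen on C6, oxygen on C5 and a free ortho carbon C4a. A vinylketene and a siloxyalkyne assemble exactly this pattern in one operation, and they deliver the three oxygens in three different states.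

## Retrosynthetic reasoning

**Protecting groups (32 ⇒ 30 ⇒ 29).** The last operations only unmask oxygen. The two methoxymethyl ethers of 30 (on O5 and O4') are cut with dilute acid through 31, and 30 comes from 29 by fluoride cleavage of the O7 silyl ether. No C–C bond is made after the flavone exists, so the acid-sensitive ortho-prenyl phenols are exposed only once, briefly, at the very end. The acetal on O5 is chosen because it survives amines, organolithium reagents and mild oxidants, and so keeps O5 out of the closure of ring C.

**Ring C, O1–C2 bond (29 ⇒ 27).** Cutting O1–C2 opens the pyranone to the ortho-hydroxyaryl ynone 27. The forward closure is a 6-endo addition of the only free hydroxyl (on C8a) to the alkyne. Routed through enaminone 28, formed with a secondary amine, the β-carbon is the sole electrophilic site and the five-membered aurone is excluded. Because O5 is capped, closure through the wrong oxygen, which would give the 6-prenyl isomer, cannot occur.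

**C4–C3 bond (27 ⇒ 26 ⇒ 17 + 23).** The ynone is cut between the carbonyl carbon C4 and the alkyne carbon C3. This divides the molecule into two halves of similar size: salicylaldehyde 17 (ring A plus C4) and arylacetylene 23 (ring B plus C2 and C3). Forward, lithium acetylide 24 adds to the aldehyde, held as phenoxide 25, and carbinol 26 is oxidised; its stereocenter is of no consequence. This is the most convergent cut available, and all three prenyl groups are in place before the union.

**C4a–C4 bond (17 ⇒ 15).** Removing the formyl carbon leads to phenol 15. The forward reaction is a magnesium-mediated ortho-formylation through 16, directed by the free hydroxyl. The other ortho carbon (C8) carries the prenyl group, so only C4a can react, and C6, para to the hydroxyl, is left alone.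

**Ring A (15 ⇒ 6 + 10), the key disconnection.** Three bonds are cut: C8a–C8, C7–C6 and C4a–C8a. Forward, diazoketone 6 gives vinylketene 11, which combines with siloxyalkyne 10 through cyclobutenone 12, dienylketene 13 and dienone 14. This is the one cut that builds the ring and at the same time fixes the place of the prenyl group (carried by the alkyne, hence ortho to the new hydroxyl) and the state of each oxygen (ketene oxygen free, alkyne oxygen silylated, enol ether oxygen as acetal). Both partners are small acyclic compounds, so the uncertain step comes early and on cheap material.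

**Diazoketone (6 ⇒ 3 ⇒ 1).** 6 goes back to methyl ketone 3 by diazo transfer after transient trifluoroacetylation (4, 5), and 3 to diketone 1 by O-alkylation of its mono-enolate 2. Diazo transfer is preferred to acylation of a diazoalkane because the latter would add to the enone double bond.

**Siloxyalkyne (10 ⇒ 7).** 10 is the O-silylated form of ynolate 9, made from an ester by one-carbon homologation through 8. The homologation inserts the new carbon between the acyl carbon and the oxygen, so the acyl carbon must already carry the prenyl CH2. That ester is 7; an ester with one more methylene would place a homoprenyl chain on C8.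

**Ring B fragment (23 ⇒ 22 ⇒ 21 ⇒ 18 + 19).** The alkyne comes from aldehyde 22 by one-carbon homologation and 22 from phenol 21 by acetal formation. The two aryl–CH2 bonds of 21 are cut back to 18 and two molecules of 19 (through 20): the phenoxide is alkylated on its ortho carbons, one after the other, while the formyl group blocks the para position and later becomes the alkyne.

## Alternatives that were turned down

**Alternative 1:** Ring B from a saturated ketone.
- Disconnection: the two aryl–CH2 bonds of ring B (C3'–CH2, C5'–CH2) are traced to enolate alkylations. Ring B is bought as ethyl 4-oxocyclohexane-1-carboxylate (A1) and aromatised later.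
- Forward key step: A1 is deprotonated with a lithium amide and alkylated with 19, twice in one flask, to give ethyl 4-oxo-3,5-diprenylcyclohexane-1-carboxylate (A2); any diastereomer serves.
- For it: an enolate carbon has no O-alkylation channel of the kind that burdens the phenoxide of 18 in step 6. The stereocenters of A2 vanish on aromatisation, and A1 is cheap.
- Against it: the step closes no ring and only decorates the easy, symmetric ring. A one-flask double alkylation must hold α,α' against α,α and against over-alkylation while enolates and products exchange protons, and the ester α-hydrogen is a third acidic site. A2 must then be raised by two dehydrogenations in the presence of two trisubstituted alkenes: halogenation–elimination attacks them, and palladium-catalysed aerobic dehydrogenation risks allylic oxidation or alkene migration. The ester still has to become the alkyne, about three more steps.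
- Comparison: on how cleanly the prenyl C–C bonds are made, alternative 1 is probably stronger than step 6. The chosen route instead reaches 23 in three steps from 18 and spends its key step on ring A, which alternative 1 leaves untouched; the C8 versus C6 question would remain open.

**Alternative 2:** Ring A closed last by an acylketene.
- Disconnection: the C4a–C5 bond, cut in the mono-protected flavone A4. Ring A is made on a finished 2-aryl-4-pyranone that carries the C8–C7–C6–C5 chain on the carbon that becomes C8a.
- Forward key step: thermolysis of the acyl Meldrum's acid A3 releases an acylketene. The enol of the C7 ketone, the pyranone C4a=C8a bond and the ketene form a triene that closes by 6π electrocyclisation (equivalently, the ketene C-acylates the nucleophilic pyranone carbon C4a). Tautomerisation gives the resorcinol ring of A4, which is Epimedonin L carrying a single methoxymethyl ether on the ring B hydroxyl. A4 is the same compound as 31.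
- For it: in A4 ring A is formed as the free 5,7-diol, so ring A needs no protecting group and only one acetal is left to remove. The prenyl group is locked on C8 by the chain, and the step is late and convergent. On protecting-group economy and on the length of the endgame, the path through A4 beats the chosen route.
- Against it: A3 is a demanding precursor, a 2,6-disubstituted pyranone with a branched β-keto acid side chain whose C8–H is doubly activated; it would take at least as many steps as the whole chosen route. Acylketenes are indiscriminate electrophiles (dimerisation, O-acylation by the enol or the pyranone carbonyl oxygen). The pyranone C4a=C8a bond is part of a stabilised vinylogous ester and a reluctant 2π partner, and the closure to A4 passes through a dearomatised pyranone.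
- Comparison: closure of an acylketene onto a 4-pyranone has little precedent, so the largest risk would sit at the last C–C bond formation, the one that makes A4, with all three prenyl groups on board. In the chosen route the uncertain step is early, uses compounds at most two steps from commercial materials, and belongs to an established reaction class.

**Alternative 3:** Ring B by a [3+3] condensation.
- Disconnection: ring B is cut at C2'–C3' and C5'–C6' into a three-carbon ketone unit and a three-carbon dialdehyde unit.
- Forward key step: the symmetric ketone 2,10-dimethylundeca-2,9-dien-6-one (A5, 1,3-diprenylacetone) condenses at both α-carbons with the two formyl groups of ethyl 2-formyl-3-oxopropanoate (A6) under an alkoxide base. Two aldol condensations and tautomerisation give ethyl 4-hydroxy-3,5-diprenylbenzoate (A7).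
- For it: both prenyl groups are in the ring from the start, with no O- versus C-alkylation and no mono/bis mixture. Condensation of dialkyl ketones with 2-substituted malondialdehydes is an established phenol synthesis. As a way to a clean 2,6-diprenylphenol it is likely more reliable than step 6.
- Against it: neither A5 nor A6 is a shelf compound (A5 needs two alkylations with 19 and a decarboxylation, A6 a formylation). A7 is an ester that needs reduction, oxidation and homologation before it equals 23, so ring B would cost roughly twice as many steps. Like alternative 1, it builds from scratch the ring that 18 already provides and leaves ring A unsolved.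
- Comparison: A7 could be grafted onto the chosen route (it converges on 21 after adjustment of the oxidation level) if step 6 proved unworkable. As a strategy, however, it puts the ring-forming event where the target is easy; the chosen route puts it where the target is hard.

Key step: step 4

## Route

**Step 1**
Reactants: 1 2,3-butanedione
Product: 3 3-(methoxymethoxy)but-3-en-2-one, via potassium enolate 2 (not isolated)
Conditions: KN(SiMe3)2, THF, −78 °C (1 added slowly); then MOMCl, DMPU, −78 to 0 °C
Reagents that add atoms: chloromethyl methyl ether (MOMCl), COCCl
Why: Enolate O-alkylation: slow addition of 1 to the amide base keeps free diketone scarce and so holds back aldol self-condensation, and the hard, oxocarbenium-like chloride should attack the potassium enolate 2 at oxygen in the dipolar medium. The methoxymethyl group is chosen because it survives every basic and nucleophilic step that follows and leaves under mild acid.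

**Step 2**
Reactants: 3 3-(methoxymethoxy)but-3-en-2-one
Product: 6 1-diazo-3-(methoxymethoxy)but-3-en-2-one, via lithium dienolate 4 (not isolated), via trifluoroacetyl diketone 5 (not isolated)
Conditions: LiN(SiMe3)2, THF, −78 °C; CF3CO2CH2CF3; then MsN3, Et3N, H2O, MeCN, rt
Reagents that add atoms: methanesulfonyl azide, CS(=O)(=O)N=[N+]=[N-]; 2,2,2-trifluoroethyl trifluoroacetate, O=C(OCC(F)(F)F)C(F)(F)F (its acyl group is carried by 5 only)
Why: Detrifluoroacetylative Regitz diazo transfer: Claisen acylation of the only enolisable position (the methyl group, via 4) gives 5, which is not purified, and the sulfonyl azide then delivers N2 while the trifluoroacetyl group leaves on the sulfonamide nitrogen. This avoids a diazoalkane, which would add to the enone double bond.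

**Step 3**
Reactants: 7 ethyl 4-methylpent-3-enoate
Product: 10 triisopropyl[(5-methylhex-4-en-1-yn-1-yl)oxy]silane, via dibromo enolate 8 (not isolated), via lithium ynolate 9 (not isolated)
Conditions: CH2Br2, lithium 2,2,6,6-tetramethylpiperidide, THF, −78 °C; LiN(SiMe3)2; n-BuLi, −78 °C to rt; then iPr3SiCl, −78 °C to rt
Reagents that add atoms: dibromomethane, BrCBr; chlorotriisopropylsilane, CC(C)[Si](Cl)(C(C)C)C(C)C
Why: Kowalski ester homologation halted at the ynolate: LiCHBr2 adds to the ester, the dibromomethyl ketone is held as enolate 8, bromine–lithium exchange and 1,2-shift of the prenyl group give ynolate 9, and the bulky silyl chloride silylates 9 on oxygen, not on carbon. The sequence inserts one carbon, so the acyl carbon of the ester must already carry the prenyl CH2 (7); an ester one methylene longer would put a homoprenyl group on C8.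

**Step 4**
Reactants: 6 1-diazo-3-(methoxymethoxy)but-3-en-2-one, 10 triisopropyl[(5-methylhex-4-en-1-yn-1-yl)oxy]silane
Product: 15 5-(methoxymethoxy)-2-prenyl-3-[(triisopropylsilyl)oxy]phenol, via vinylketene 11 (not isolated), via vinylcyclobutenone 12 (not isolated), via dienylketene 13 (not isolated), via cyclohexadienone 14 (not isolated)
Conditions: hν (254 nm, low-pressure Hg lamp), 10 in slight excess, CH2Cl2, rt; then toluene, 80 °C
Reagents that add atoms: none
Why: Irradiation expels N2 from 6 and the photochemical Wolff rearrangement gives vinylketene 11. The ketene carbon of 11 (future C8a) bonds to the nucleophilic, prenyl-bearing carbon of 10 (C8) and the ketene α-carbon (C6) to the siloxy-bearing carbon (C7) in a regioselective [2+2] cycloaddition that gives the 4-vinylcyclobutenone 12. Reversible 4π electrocyclic opening of 12 (conrotatory on heating, also driven by light) cuts the old ketene C=C bond and gives dienylketene 13, and ring A then closes by thermal disrotatory 6π electrocyclisation between the ketene carbon and the CH2 terminus of the enol ether (C8a–C4a); cyclohexadienone 14 tautomerises to phenol 15. The closest known reaction type is the second-generation Danheiser benzannulation of α-diazo enones with siloxyalkynes, which gives resorcinol monosilyl ethers. No stereocenter is formed in 15; the one in 12 is lost on ring opening. The step needs regioselectivity in the [2+2] event, and the oxygen lone pair of the ynol ether secures it by making the prenyl-bearing carbon the nucleophile, so that prenyl ends ortho and siloxy meta to the new hydroxyl; it also needs chemoselectivity, and the electron-rich alkyne should capture the ketene far faster than the trisubstituted prenyl alkene does. Because the ring opening of 12 is reversible, only the geometry of 13 that can cyclise is drained, so the sense of rotation need not be controlled, and the final heating converts any 12 that is left. The three oxygens leave the step in three states: free hydroxyl on C8a (from the ketene), silyl ether on C7 (from the alkyne) and acetal on C5 (from the enol ether), with C4a the only open ortho carbon.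

**Step 5**
Reactants: 15 5-(methoxymethoxy)-2-prenyl-3-[(triisopropylsilyl)oxy]phenol
Product: 17 2-hydroxy-6-(methoxymethoxy)-3-prenyl-4-[(triisopropylsilyl)oxy]benzaldehyde, via salicyl alcohol 16 (not isolated)
Conditions: MgCl2, Et3N, (CH2O)n, THF, reflux
Reagents that add atoms: paraformaldehyde (as formaldehyde), C=O
Why: Casnati–Skattebøl ortho-formylation: the magnesium phenoxide of 15 delivers the one-carbon electrophile to an ortho carbon only, giving the chelated salicyl alcohol 16, which a second equivalent of formaldehyde oxidises by hydride transfer. C8 is blocked by the prenyl group, so C4a is the only site, and the para carbon C6 is not reached by the chelate; silyl ether, acetal and alkene should tolerate the mild, basic medium.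

**Step 6**
Reactants: 18 4-hydroxybenzaldehyde, 19 prenyl bromide (1-bromo-3-methylbut-2-ene)
Product: 21 4-hydroxy-3,5-diprenylbenzaldehyde, via monoprenyl phenol 20 (not isolated)
Conditions: 19 (excess, added in portions), KOH, H2O, rt
Reagents that add atoms: prenyl bromide 19 (second equivalent), CC(C)=CCBr
Why: Ortho C-alkylation of a phenoxide in water, run twice in one flask so that two molecules of 19 are consumed: hydrogen bonding shields the oxygen, the para position is blocked by the formyl group, and the allylic bromide is taken up at its primary terminus, first at one ortho carbon (giving 20) and then, with the second equivalent, at the other. O-prenyl ether and leftover 20 are expected by-products; they are separable and 20 can be resubmitted, which is acceptable for a first step from commodity chemicals.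

**Step 7**
Reactants: 21 4-hydroxy-3,5-diprenylbenzaldehyde
Product: 22 4-(methoxymethoxy)-3,5-diprenylbenzaldehyde
Conditions: MOMCl, iPr2NEt, CH2Cl2, 0 °C to rt
Reagents that add atoms: chloromethyl methyl ether (MOMCl), COCCl
Why: Williamson-type acetal formation on the acidic para-formyl phenol; the small chloromethyl ether reaches the oxygen between the two ortho prenyl groups. The acetal is inert to the carbonate, organolithium, oxidant and amine used before it is removed in step 13.

**Step 8**
Reactants: 22 4-(methoxymethoxy)-3,5-diprenylbenzaldehyde
Product: 23 5-ethynyl-2-(methoxymethoxy)-1,3-diprenylbenzene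
Conditions: MeC(O)C(N2)P(O)(OMe)2, K2CO3, MeOH, rt
Reagents that add atoms: dimethyl (1-diazo-2-oxopropyl)phosphonate, COP(=O)(OC)C(=[N+]=[N-])C(C)=O
Why: Seyferth–Gilbert homologation with the Ohira–Bestmann reagent: methanolysis of the reagent gives the diazomethylphosphonate anion, which olefinates the aldehyde; loss of N2 and 1,2-hydrogen shift give the terminal alkyne. Carbonate in methanol is harmless to the acetal and the alkenes.

**Step 9**
Reactants: 23 5-ethynyl-2-(methoxymethoxy)-1,3-diprenylbenzene, 17 2-hydroxy-6-(methoxymethoxy)-3-prenyl-4-[(triisopropylsilyl)oxy]benzaldehyde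
Product: 26 racemic propargylic alcohol (ring A–CH(OH)–C≡C–ring B), via lithium acetylide 24 (not isolated), via lithium phenoxide 25 (not isolated)
Conditions: 23, n-BuLi, THF, −78 °C; 17, LiN(SiMe3)2, THF, −78 °C; combine, −78 to 0 °C; then aq NH4Cl
Reagents that add atoms: none
Why: 1,2-Addition of a lithium acetylide to an aldehyde; the phenol of 17 is first converted into phenoxide 25 with a non-nucleophilic amide so that no acetylide is spent as base, and the small, linear nucleophile should still reach the flanked, deactivated formyl group on warming. The new carbinol centre is formed racemic and is removed by oxidation in step 10.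

**Step 10**
Reactants: 26 racemic propargylic alcohol
Product: 27 ortho-hydroxyaryl ynone (ring A–C(=O)–C≡C–ring B)
Conditions: MnO2, CH2Cl2, rt
Reagents that add atoms: none
Why: MnO2 oxidises the doubly activated (benzylic and propargylic) alcohol selectively under neutral conditions; the free phenol, the prenyl alkenes, the acetals and the silyl ether should not be touched. The ynone is stabilised by the hydrogen bond from the C8a hydroxyl.

**Step 11**
Reactants: 27 ortho-hydroxyaryl ynone
Product: 29 5,4'-bis(methoxymethoxy)-7-[(triisopropylsilyl)oxy]-8,3',5'-triprenylflavone, via enaminone 28 (not isolated)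
Conditions: Et2NH, EtOH, rt to 60 °C
Reagents that add atoms: none
Why: Amine-mediated 6-endo cyclisation of an ortho-hydroxyaryl ynone: aza-Michael addition of the secondary amine gives enaminone 28, whose β-carbon is the only electrophilic site, so the C8a hydroxyl closes the O1–C2 bond by addition–elimination and the amine is released; the 5-exo path to an aurone is closed off. O5 is capped as its acetal, so only the oxygen next to the prenyl group can cyclise, which fixes the 8-prenyl constitution; any silyl ether lost under these conditions converges on 30 after step 12.

**Step 12**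
Reactants: 29 5,4'-bis(methoxymethoxy)-7-[(triisopropylsilyl)oxy]-8,3',5'-triprenylflavone
Product: 30 7-hydroxy-5,4'-bis(methoxymethoxy)-8,3',5'-triprenylflavone
Conditions: Bu4NF, AcOH, THF, 0 °C
Reagents that add atoms: none
Why: Fluoride cleavage of the aryl silyl ether, buffered with acetic acid so that the acidic C7 phenoxide is not exposed to base and air. The acetals and alkenes are inert.

**Step 13**
Reactants: 30 7-hydroxy-5,4'-bis(methoxymethoxy)-8,3',5'-triprenylflavone
Product: 32 Epimedonin L, via mono-ether 31 (not isolated)
Conditions: HCl (3 M aq), MeOH, 40 °C
Reagents that add atoms: none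
Why: Acid-catalysed acetal exchange with methanol removes both methoxymethyl groups; the chelated C5 ether is expected to go first (31), the twisted, hindered C4' ether second. Dilute acid, mild temperature and a short reaction time are chosen so that the ortho-prenyl phenols do not cyclise to chromans.

## Compound list

1 | 2,3-butanedione | CC(=O)C(C)=O | starting material
2 | potassium 3-oxobut-1-en-2-olate | [K+].[O-]C(=C)C(C)=O | intermediate
3 | 3-(methoxymethoxy)but-3-en-2-one | COCOC(=C)C(C)=O | intermediate
4 | lithium 3-(methoxymethoxy)buta-1,3-dien-2-olate | [Li+].[O-]C(=C)C(=C)OCOC | intermediate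
5 | 1,1,1-trifluoro-5-(methoxymethoxy)hex-5-ene-2,4-dione | C=C(OCOC)C(=O)CC(=O)C(F)(F)F | intermediate
6 | 1-diazo-3-(methoxymethoxy)but-3-en-2-one | C=C(OCOC)C(=O)C=[N+]=[N-] | intermediate
7 | ethyl 4-methylpent-3-enoate | CCOC(=O)CC=C(C)C | starting material
8 | lithium 1,1-dibromo-5-methylhexa-1,4-dien-2-olate | [Li+].[O-]C(CC=C(C)C)=C(Br)Br | intermediate
9 | lithium 5-methylhex-4-en-1-yn-1-olate | [Li+].[O-]C#CCC=C(C)C | intermediate
10 | triisopropyl[(5-methylhex-4-en-1-yn-1-yl)oxy]silane | CC(C)=CCC#CO[Si](C(C)C)(C(C)C)C(C)C | intermediate
11 | 3-(methoxymethoxy)buta-1,3-dien-1-one | C=C(OCOC)C=C=O | intermediate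
12 | 4-[1-(methoxymethoxy)ethenyl]-2-prenyl-3-[(triisopropylsilyl)oxy]cyclobut-2-en-1-one (racemic) | C=C(OCOC)C1C(=O)C(CC=C(C)C)=C1O[Si](C(C)C)(C(C)C)C(C)C | intermediate
13 | (3E)-5-(methoxymethoxy)-2-prenyl-3-[(triisopropylsilyl)oxy]hexa-1,3,5-trien-1-one (ketene arm and enol ether arm cis) | C=C(OCOC)\C=C(O[Si](C(C)C)(C(C)C)C(C)C)/C(CC=C(C)C)=C=O | intermediate
14 | 5-(methoxymethoxy)-2-prenyl-3-[(triisopropylsilyl)oxy]cyclohexa-2,4-dien-1-one | O=C1CC(OCOC)=CC(O[Si](C(C)C)(C(C)C)C(C)C)=C1CC=C(C)C | intermediate
15 | 5-(methoxymethoxy)-2-(3-methylbut-2-en-1-yl)-3-[(triisopropylsilyl)oxy]phenol | COCOc1cc(O)c(CC=C(C)C)c(O[Si](C(C)C)(C(C)C)C(C)C)c1 | intermediate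
16 | 2-(hydroxymethyl)-3-(methoxymethoxy)-6-prenyl-5-[(triisopropylsilyl)oxy]phenol (as its magnesium chelate) | OCc1c(O)c(CC=C(C)C)c(O[Si](C(C)C)(C(C)C)C(C)C)cc1OCOC | intermediate
17 | 2-hydroxy-6-(methoxymethoxy)-3-(3-methylbut-2-en-1-yl)-4-[(triisopropylsilyl)oxy]benzaldehyde | O=Cc1c(O)c(CC=C(C)C)c(O[Si](C(C)C)(C(C)C)C(C)C)cc1OCOC | intermediate
18 | 4-hydroxybenzaldehyde | O=Cc1ccc(O)cc1 | starting material
19 | prenyl bromide (1-bromo-3-methylbut-2-ene) | CC(C)=CCBr | starting material
20 | 4-hydroxy-3-(3-methylbut-2-en-1-yl)benzaldehyde | O=Cc1ccc(O)c(CC=C(C)C)c1 | intermediate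
21 | 4-hydroxy-3,5-bis(3-methylbut-2-en-1-yl)benzaldehyde | O=Cc1cc(CC=C(C)C)c(O)c(CC=C(C)C)c1 | intermediate
22 | 4-(methoxymethoxy)-3,5-bis(3-methylbut-2-en-1-yl)benzaldehyde | O=Cc1cc(CC=C(C)C)c(OCOC)c(CC=C(C)C)c1 | intermediate
23 | 5-ethynyl-2-(methoxymethoxy)-1,3-bis(3-methylbut-2-en-1-yl)benzene | C#Cc1cc(CC=C(C)C)c(OCOC)c(CC=C(C)C)c1 | intermediate
24 | lithium [4-(methoxymethoxy)-3,5-diprenylphenyl]ethynide | [Li+].[C-]#Cc1cc(CC=C(C)C)c(OCOC)c(CC=C(C)C)c1 | intermediate
25 | lithium 2-formyl-3-(methoxymethoxy)-6-prenyl-5-[(triisopropylsilyl)oxy]phenolate | [Li+].[O-]c1c(C=O)c(OCOC)cc(O[Si](C(C)C)(C(C)C)C(C)C)c1CC=C(C)C | intermediate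
26 | 2-{1-hydroxy-3-[4-(methoxymethoxy)-3,5-diprenylphenyl]prop-2-yn-1-yl}-3-(methoxymethoxy)-6-prenyl-5-[(triisopropylsilyl)oxy]phenol (racemic) | OC(C#Cc1cc(CC=C(C)C)c(OCOC)c(CC=C(C)C)c1)c1c(O)c(CC=C(C)C)c(O[Si](C(C)C)(C(C)C)C(C)C)cc1OCOC | intermediate
27 | 1-{2-hydroxy-6-(methoxymethoxy)-3-prenyl-4-[(triisopropylsilyl)oxy]phenyl}-3-[4-(methoxymethoxy)-3,5-diprenylphenyl]prop-2-yn-1-one | O=C(C#Cc1cc(CC=C(C)C)c(OCOC)c(CC=C(C)C)c1)c1c(O)c(CC=C(C)C)c(O[Si](C(C)C)(C(C)C)C(C)C)cc1OCOC | intermediate
28 | (E)-3-(diethylamino)-1-{2-hydroxy-6-(methoxymethoxy)-3-prenyl-4-[(triisopropylsilyl)oxy]phenyl}-3-[4-(methoxymethoxy)-3,5-diprenylphenyl]prop-2-en-1-one (drawn E; the push–pull double bond rotates easily) | CCN(CC)/C(=C/C(=O)c1c(O)c(CC=C(C)C)c(O[Si](C(C)C)(C(C)C)C(C)C)cc1OCOC)c1cc(CC=C(C)C)c(OCOC)c(CC=C(C)C)c1 | intermediate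
29 | 5-(methoxymethoxy)-2-[4-(methoxymethoxy)-3,5-diprenylphenyl]-8-prenyl-7-[(triisopropylsilyl)oxy]-4H-chromen-4-one | COCOc1cc(O[Si](C(C)C)(C(C)C)C(C)C)c(CC=C(C)C)c2oc(-c3cc(CC=C(C)C)c(OCOC)c(CC=C(C)C)c3)cc(=O)c12 | intermediate
30 | 7-hydroxy-5-(methoxymethoxy)-2-[4-(methoxymethoxy)-3,5-diprenylphenyl]-8-prenyl-4H-chromen-4-one | COCOc1cc(O)c(CC=C(C)C)c2oc(-c3cc(CC=C(C)C)c(OCOC)c(CC=C(C)C)c3)cc(=O)c12 | intermediate
31 | 5,7-dihydroxy-2-[4-(methoxymethoxy)-3,5-diprenylphenyl]-8-prenyl-4H-chromen-4-one | COCOc1c(CC=C(C)C)cc(cc1CC=C(C)C)-c1cc(=O)c2c(O)cc(O)c(CC=C(C)C)c2o1 | intermediate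
32 | Epimedonin L, 5,7-dihydroxy-2-[4-hydroxy-3,5-bis(3-methylbut-2-en-1-yl)phenyl]-8-(3-methylbut-2-en-1-yl)-4H-chromen-4-one | CC(C)=CCc1cc(-c2cc(=O)c3c(O)cc(O)c(CC=C(C)C)c3o2)cc(CC=C(C)C)c1O | target

## Step count and least certain steps

Total step count: 13. Longest linear sequence: 9 steps (steps 1, 2, 4, 5, 9, 10, 11, 12, 13, from 1 to 32).

**Step 4 (key step).** The photogenerated vinylketene may be consumed by dimerisation, or by O-acylation of phenol already formed, faster than by the alkyne. The diazoketone may undergo dipolar cycloaddition before it is photolysed. Conversion of the cyclobutenone may stall. Fallback: ring A by classical phloroglucinol chemistry, setting out from 19 and purchased 2,4,6-trihydroxybenzaldehyde. C-prenylation with 19 and DBU in THF should give 2,4,6-trihydroxy-3-prenylbenzaldehyde F1. iPr3SiCl and imidazole should silylate its non-chelated, most acidic hydroxyl (para to the formyl group) to give 2,6-dihydroxy-3-prenyl-4-[(triisopropylsilyl)oxy]benzaldehyde F2. One equivalent of MOMCl with iPr2NEt should then cap the less hindered of the two chelated hydroxyls, the one not flanked by the prenyl group, and so arrive at 17. The route is rejoined at 17, and steps 4 and 5 are bypassed. This fallback gives up regiocontrol by construction and relies on selectivity among hydroxyls.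

**Step 3.** The doubly activated α-methylene of 7 (allylic and next to the ester) may lose a proton to the carbenoid or amide bases instead of the carbonyl being attacked, and the skipped double bond may migrate under base at the ynolate stage. Fallback: oxidation of an acetylide, setting out from 19. Coupling of 19 with (trimethylsilyl)ethynylmagnesium bromide under CuBr catalysis should give trimethyl(5-methylhex-4-en-1-yn-1-yl)silane F3. K2CO3 in methanol frees 5-methylhex-4-en-1-yne F4. n-BuLi at −78 °C gives its lithium acetylide F5, which LiOOtBu should oxidise to ynolate 9. Trapping with iPr3SiOTf returns to the route at 10.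

**Step 1.** Aldol addition of enolate 2 to unreacted diketone may outrun deprotonation, and some C-alkylation may compete. Fallback, setting out from 1: soft enolisation and silylation (Me3SiCl, Et3N, DMF) should give 3-[(trimethylsilyl)oxy]but-3-en-2-one F6. Fluoride-triggered desilylation in the presence of MOMCl (CsF or Bu4N[Ph3SiF2], MeCN, low temperature) releases the enolate only when no free diketone is present and should deliver 3, where the route is rejoined.

**Step 6.** O-alkylation, arrest at the mono-alkyl stage and hydrolysis of the allylic bromide in water may leave little of the dialkylated phenol. Fallback by cross-coupling, setting out from 18. Bromination (Br2, AcOH) gives 3,5-dibromo-4-hydroxybenzaldehyde F7 and MOMCl with iPr2NEt gives 3,5-dibromo-4-(methoxymethoxy)benzaldehyde F8. A double Stille coupling of F8 with tributyl(3-methylbut-2-en-1-yl)stannane (Pd(PPh3)4, zerovalent palladium, DMF, 90 °C) should form both aryl–CH2 bonds at the less hindered allyl terminus and return to the route at 22.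

**Step 13.** Under Brønsted acid the free ortho phenols may add to the prenyl alkenes (chroman formation), or the alkenes may take up solvent, in competition with acetal cleavage. Fallback without protic acid, setting out from 29. Me3SiOTf with 2,2'-bipyridyl in CH2Cl2 at 0 °C should convert both aryl methoxymethyl ethers into aryl trimethylsilyl ethers, giving the tris-silyl flavone F9. Bu4NF buffered with AcOH then removes all three silyl groups and returns to the route at 32, bypassing 30 and 31.

## Further compounds

F1 | step 4 | 2,4,6-trihydroxy-3-(3-methylbut-2-en-1-yl)benzaldehyde | O=Cc1c(O)cc(O)c(CC=C(C)C)c1O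
F2 | step 4 | 2,6-dihydroxy-3-(3-methylbut-2-en-1-yl)-4-[(triisopropylsilyl)oxy]benzaldehyde | O=Cc1c(O)cc(O[Si](C(C)C)(C(C)C)C(C)C)c(CC=C(C)C)c1O
F3 | step 3 | trimethyl(5-methylhex-4-en-1-yn-1-yl)silane | CC(C)=CCC#C[Si](C)(C)C
F4 | step 3 | 5-methylhex-4-en-1-yne | CC(C)=CCC#C
F5 | step 3 | lithium 5-methylhex-4-en-1-yn-1-ide | [Li+].[C-]#CCC=C(C)C
F6 | step 1 | 3-[(trimethylsilyl)oxy]but-3-en-2-one | CC(=O)C(=C)O[Si](C)(C)C
F7 | step 6 | 3,5-dibromo-4-hydroxybenzaldehyde | O=Cc1cc(Br)c(O)c(Br)c1
F8 | step 6 | 3,5-dibromo-4-(methoxymethoxy)benzaldehyde | O=Cc1cc(Br)c(OCOC)c(Br)c1
F9 | step 13 | 2-{3,5-diprenyl-4-[(trimethylsilyl)oxy]phenyl}-8-prenyl-7-[(triisopropylsilyl)oxy]-5-[(trimethylsilyl)oxy]-4H-chromen-4-one | C[Si](C)(C)Oc1cc(O[Si](C(C)C)(C(C)C)C(C)C)c(CC=C(C)C)c2oc(-c3cc(CC=C(C)C)c(O[Si](C)(C)C)c(CC=C(C)C)c3)cc(=O)c12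
A1 | alternative 1 | ethyl 4-oxocyclohexane-1-carboxylate | CCOC(=O)C1CCC(=O)CC1
A2 | alternative 1 | ethyl 4-oxo-3,5-diprenylcyclohexane-1-carboxylate (drawn all-cis; any diastereomer serves) | CCOC(=O)[C@H]1C[C@@H](CC=C(C)C)C(=O)[C@@H](CC=C(C)C)C1
A3 | alternative 2 | 5-(1-hydroxy-2-{6-[4-(methoxymethoxy)-3,5-diprenylphenyl]-4-oxo-4H-pyran-2-yl}-5-methylhex-4-en-1-ylidene)-2,2-dimethyl-1,3-dioxane-4,6-dione (racemic) | COCOc1c(CC=C(C)C)cc(cc1CC=C(C)C)-c1cc(=O)cc(o1)C(CC=C(C)C)C(O)=C1C(=O)OC(C)(C)OC1=O
A4 | alternative 2 | 4'-O-(methoxymethyl) Epimedonin L | COCOc1c(CC=C(C)C)cc(cc1CC=C(C)C)-c1cc(=O)c2c(O)cc(O)c(CC=C(C)C)c2o1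
A5 | alternative 3 | 2,10-dimethylundeca-2,9-dien-6-one | CC(C)=CCCC(=O)CCC=C(C)C
A6 | alternative 3 | ethyl 2-formyl-3-oxopropanoate | CCOC(=O)C(C=O)C=O
A7 | alternative 3 | ethyl 4-hydroxy-3,5-bis(3-methylbut-2-en-1-yl)benzoate | CCOC(=O)c1cc(CC=C(C)C)c(O)c(CC=C(C)C)c1
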